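The route rests on one disconnection at C4, the quaternary carbinol carbon of the oxolane ring: its hydroxyl and its CH2–aryl arm are read as the two ends of an exocyclic C4=CH2 alkene. A single three-component radical oxyarylation joins an aryl radical from a diazonium salt to that CH2 and caps the resulting tertiary C4 radical with TEMPO, so the C–aryl bond, the C4–O bond and the C4 stereocentre arise together without ring closure. The precursor is a trans-2-aryl-4-methylideneoxolane that already holds C2 and C3 in the correct configuration and carries the target's acetate on the C3 CH2O arm, leaving only N–O cleavage and debenzylation.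

Key step: step 9

Remark: the oxolane is numbered O1, C2 (aryl-bearing), C3, C4 (carbinol), C5; C9 is the CH2O carbon on C3 and C7' the benzylic CH2 on C4; 4-(benzyloxy)-3-methoxybenzaldehyde (O-benzylvanillin) is assumed to be purchased.

Step 1
Reactants: 1 4-(benzyloxy)-3-methoxybenzaldehyde; 2 vinylmagnesium bromide
Product: 3 rac-1-[4-(benzyloxy)-3-methoxyphenyl]prop-2-en-1-ol
Conditions: THF, 0 °C; then sat. aq. NH4Cl
Reagents that add atoms: none
Why: Grignard 1,2-addition of the vinyl nucleophile to the aromatic aldehyde should give the racemic secondary allylic alcohol, and the mild ammonium chloride quench avoids ionisation of the electron-rich benzylic carbinol.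

Step 2
Reactants: 3 rac-1-[4-(benzyloxy)-3-methoxyphenyl]prop-2-en-1-ol
Product: 4 (R)-[4-(benzyloxy)-3-methoxyphenyl][(2S)-oxiran-2-yl]methanol
Conditions: Ti(OiPr)4, diisopropyl D-(−)-tartrate, TBHP (0.45 equiv), 4 Å MS, CH2Cl2, −20 °C
Reagents that add atoms: tert-butyl hydroperoxide, CC(C)(C)OO
Why: In this Sharpless kinetic resolution the titanium–D-tartrate catalyst should epoxidise the (S)-alcohol much faster than its antipode and deliver oxygen to give the erythro epoxy alcohol, which sets the oxirane carbon as S while the carbinol carbon keeps its configuration (now designated R), the sub-stoichiometric oxidant leaving the (R)-alcohol behind for chromatographic removal.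

Step 3
Reactants: 4 (R)-[4-(benzyloxy)-3-methoxyphenyl][(2S)-oxiran-2-yl]methanol; 5 propargyl bromide
Product: 6 (2S)-2-[(R)-[4-(benzyloxy)-3-methoxyphenyl](prop-2-yn-1-yloxy)methyl]oxirane
Conditions: NaH (added last), Bu4NI (cat.), THF, 0 °C
Reagents that add atoms: none
Why: In this Williamson ether synthesis the sodium alkoxide, formed in the presence of the reactive propargylic bromide in an aprotic solvent at 0 °C, should be alkylated faster than it can undergo Payne rearrangement, and neither stereocentre is touched.

Step 4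
Reactants: 6 (2S)-2-[(R)-[4-(benzyloxy)-3-methoxyphenyl](prop-2-yn-1-yloxy)methyl]oxirane
Product: 7 [(2S,3R)-2-[4-(benzyloxy)-3-methoxyphenyl]-4-methylideneoxolan-3-yl]methanol
Conditions: Cp2TiCl2 (2.5 equiv), Zn dust, THF, rt; then 1 M HCl, 0 °C
Reagents that add atoms: none
Why: Cp2TiCl (trivalent titanium) should open the oxirane by electron transfer to the secondary β-titanoxy radical, which closes by 5-exo-dig radical cyclisation onto the alkyne before the vinyl radical takes hydrogen from THF, the oxirane stereocentre being erased in the radical and C3 being set trans to the C2 aryl group because the transition state places the aryl group and the CH2O–Ti arm on opposite faces of the forming ring.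

Step 5
Reactants: 7 [(2S,3R)-2-[4-(benzyloxy)-3-methoxyphenyl]-4-methylideneoxolan-3-yl]methanol
Product: 8 [(2S,3R)-2-[4-(benzyloxy)-3-methoxyphenyl]-4-methylideneoxolan-3-yl]methyl acetate
Conditions: Ac2O, pyridine, DMAP (cat.), CH2Cl2, 0 °C to rt
Reagents that add atoms: acetic anhydride, CC(=O)OC(C)=O
Why: DMAP-catalysed acylation of the unhindered primary alcohol should install the C9 acetate of the target before the key step, so that no protecting-group exchange is needed afterwards.

Step 6
Reactants: 9 2-methoxy-4-nitrophenol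
Product: 10 1-(benzyloxy)-2-methoxy-4-nitrobenzene
Conditions: BnBr, K2CO3, DMF, 60 °C
Reagents that add atoms: benzyl bromide, BrCc1ccccc1
Why: Williamson O-benzylation of the acidic nitrophenol with a benzylic halide and carbonate base is a standard, high-yielding etherification.

Step 7
Reactants: 10 1-(benzyloxy)-2-methoxy-4-nitrobenzene
Product: 11 4-(benzyloxy)-3-methoxyaniline
Conditions: Fe powder, NH4Cl, EtOH–H2O, 80 °C
Reagents that add atoms: none
Why: Béchamp-type reduction of the nitroarene by iron proceeds by electron transfer and should spare the benzyl ether that catalytic hydrogenation would cleave.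

Step 8
Reactants: 11 4-(benzyloxy)-3-methoxyaniline
Product: 12 4-(benzyloxy)-3-methoxybenzenediazonium tetrafluoroborate
Conditions: NaNO2, 48% aq. HBF4, H2O–MeCN, 0 °C; precipitation with Et2O, stored cold in the dark
Reagents that add atoms: sodium nitrite, [Na+].[O-]N=O; tetrafluoroboric acid, [H+].F[B-](F)(F)F
Why: Diazotisation of the aniline by nitrous acid in the presence of the non-nucleophilic tetrafluoroborate counter-ion should give an isolable arenediazonium salt, the electron-rich ring stabilising the cation.

Step 9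
Reactants: 8 [(2S,3R)-2-[4-(benzyloxy)-3-methoxyphenyl]-4-methylideneoxolan-3-yl]methyl acetate; 12 4-(benzyloxy)-3-methoxybenzenediazonium tetrafluoroborate; 13 TEMPO (2,2,6,6-tetramethylpiperidin-1-oxyl)
Product: 15 [(2S,3R,4S)-2-[4-(benzyloxy)-3-methoxyphenyl]-4-{[4-(benzyloxy)-3-methoxyphenyl]methyl}-4-[(2,2,6,6-tetramethylpiperidin-1-yl)oxy]oxolan-3-yl]methyl acetate, via TEMPONa 14 (not isolated)
Conditions: 13, Na, THF, rt (gives 14); 14 (2.8 equiv) added by syringe pump over 3 h to 8 and 12 (3 equiv) in PhCF3, rt
Reagents that add atoms: none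
Why: Single-electron transfer from the aminoxyl anion 14 to the diazonium cation of 12 releases N2, an aryl radical and TEMPO; the aryl radical adds to the unsubstituted CH2 terminus of the 1,1-disubstituted alkene of 8, and the tertiary C4 radical so formed is captured by the persistent nitroxide, so the C7'–aryl and C4–O bonds form in one operation. The closest known reaction type is the radical carboaminoxylation (Meerwein-type oxyarylation) of alkenes with arenediazonium salts and TEMPONa. No ring is closed. The new C4 stereocentre is set in the radical–nitroxide coupling, where the bulky nitroxide should approach the planar C4 radical on the ring face opposite the adjacent C3 acetoxymethyl arm, placing oxygen trans to C9 and the new benzyl arm cis to it (4S). The step needs regioselectivity, secured by the open CH2 terminus and the stability of the tertiary radical; facial selectivity, secured by the C3 substituent next to the radical centre; and tolerance of the acetate, secured by slow addition of 14 into an excess of 12 so that electron transfer outruns acyl transfer. Because no cation intervenes, elimination and participation by the C9 oxygen should not compete.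

Step 10
Reactants: 15 [(2S,3R,4S)-2-[4-(benzyloxy)-3-methoxyphenyl]-4-{[4-(benzyloxy)-3-methoxyphenyl]methyl}-4-[(2,2,6,6-tetramethylpiperidin-1-yl)oxy]oxolan-3-yl]methyl acetate
Product: 16 [(2S,3R,4S)-2-[4-(benzyloxy)-3-methoxyphenyl]-4-{[4-(benzyloxy)-3-methoxyphenyl]methyl}-4-hydroxyoxolan-3-yl]methyl acetate
Conditions: Zn dust, AcOH–THF–H2O (3:1:1), 50 °C
Reagents that add atoms: none
Why: Dissolving-metal reduction by zinc in acetic acid should cleave the weak N–O bond of the protonated alkoxyamine while leaving the C4–O bond intact, so C4 keeps its configuration, and the benzyl ethers and the acetate are inert to these conditions.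

Step 11
Reactants: 16 [(2S,3R,4S)-2-[4-(benzyloxy)-3-methoxyphenyl]-4-{[4-(benzyloxy)-3-methoxyphenyl]methyl}-4-hydroxyoxolan-3-yl]methyl acetate
Product: 17 olivil monoacetate, [(2S,3R,4S)-4-hydroxy-2-(4-hydroxy-3-methoxyphenyl)-4-[(4-hydroxy-3-methoxyphenyl)methyl]oxolan-3-yl]methyl acetate
Conditions: H2 (1 atm), 10% Pd/C, EtOAc, rt, stopped as soon as 16 is consumed
Reagents that add atoms: none
Why: Catalytic hydrogenolysis should remove both aryl benzyl ethers, which cleave much faster than the benzylic C2–O1 bond of the oxolane under neutral conditions at atmospheric pressure, while the acetate, the tertiary alcohol and all three stereocentres are untouched.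

Compound list
1 | 4-(benzyloxy)-3-methoxybenzaldehyde | COc1cc(C=O)ccc1OCc1ccccc1 | starting material
2 | vinylmagnesium bromide | C=C[Mg]Br | starting material
3 | rac-1-[4-(benzyloxy)-3-methoxyphenyl]prop-2-en-1-ol | C=CC(O)c1ccc(OCc2ccccc2)c(OC)c1 | intermediate
4 | (R)-[4-(benzyloxy)-3-methoxyphenyl][(2S)-oxiran-2-yl]methanol | COc1cc([C@@H](O)[C@@H]2CO2)ccc1OCc1ccccc1 | intermediate
5 | propargyl bromide (3-bromoprop-1-yne) | C#CCBr | starting material
6 | (2S)-2-[(R)-[4-(benzyloxy)-3-methoxyphenyl](prop-2-yn-1-yloxy)methyl]oxirane | COc1cc([C@@H](OCC#C)[C@@H]2CO2)ccc1OCc1ccccc1 | intermediate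
7 | [(2S,3R)-2-[4-(benzyloxy)-3-methoxyphenyl]-4-methylideneoxolan-3-yl]methanol | C=C1CO[C@H](c2ccc(OCc3ccccc3)c(OC)c2)[C@H]1CO | intermediate
8 | [(2S,3R)-2-[4-(benzyloxy)-3-methoxyphenyl]-4-methylideneoxolan-3-yl]methyl acetate | C=C1CO[C@H](c2ccc(OCc3ccccc3)c(OC)c2)[C@H]1COC(C)=O | intermediate
9 | 2-methoxy-4-nitrophenol | COc1cc([N+](=O)[O-])ccc1O | starting material
10 | 1-(benzyloxy)-2-methoxy-4-nitrobenzene | COc1cc([N+](=O)[O-])ccc1OCc1ccccc1 | intermediate
11 | 4-(benzyloxy)-3-methoxyaniline | COc1cc(N)ccc1OCc1ccccc1 | intermediate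
12 | 4-(benzyloxy)-3-methoxybenzenediazonium tetrafluoroborate | COc1cc([N+]#N)ccc1OCc1ccccc1.F[B-](F)(F)F | intermediate
13 | TEMPO (2,2,6,6-tetramethylpiperidin-1-oxyl) | CC1(C)CCCC(C)(C)N1[O] | starting material
14 | TEMPONa (sodium 2,2,6,6-tetramethylpiperidin-1-olate) | CC1(C)CCCC(C)(C)N1[O-].[Na+] | intermediate
15 | [(2S,3R,4S)-2-[4-(benzyloxy)-3-methoxyphenyl]-4-{[4-(benzyloxy)-3-methoxyphenyl]methyl}-4-[(2,2,6,6-tetramethylpiperidin-1-yl)oxy]oxolan-3-yl]methyl acetate | COc1cc(C[C@@]2(ON3C(C)(C)CCCC3(C)C)CO[C@H](c3ccc(OCc4ccccc4)c(OC)c3)[C@H]2COC(C)=O)ccc1OCc1ccccc1 | intermediate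
16 | [(2S,3R,4S)-2-[4-(benzyloxy)-3-methoxyphenyl]-4-{[4-(benzyloxy)-3-methoxyphenyl]methyl}-4-hydroxyoxolan-3-yl]methyl acetate | COc1cc(C[C@@]2(O)CO[C@H](c3ccc(OCc4ccccc4)c(OC)c3)[C@H]2COC(C)=O)ccc1OCc1ccccc1 | intermediate
17 | olivil monoacetate, [(2S,3R,4S)-4-hydroxy-2-(4-hydroxy-3-methoxyphenyl)-4-[(4-hydroxy-3-methoxyphenyl)methyl]oxolan-3-yl]methyl acetate | COc1cc(C[C@@]2(O)CO[C@H](c3ccc(O)c(OC)c3)[C@H]2COC(C)=O)ccc1O | target

Total step count: 11 (steps 1–5 for the alkene, steps 6–8 for the diazonium salt, steps 9–11 after convergence).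
Longest linear sequence: 8 steps (1, 2, 3, 4, 5, 9, 10, 11, from compound 1).

Steps most likely to fail

Step 9 (key step). The aryl radical may be intercepted by the nitroxide or by hydrogen donors before it reaches the ring-bound alkene, or the nitroxide may couple at C4 with poor facial discrimination. The fallback builds the same C4 carbinol by polar chemistry, setting out from 7 and coming back to the route at 16. Silylation of 7 (TBSCl, imidazole, DMF) would give tert-butyl{[(2S,3R)-2-[4-(benzyloxy)-3-methoxyphenyl]-4-methylideneoxolan-3-yl]methoxy}dimethylsilane F1. Epoxidation of F1 (mCPBA, NaHCO3, CH2Cl2, 0 °C), steered to the face anti to the C3 silyloxymethyl arm, would give the C4 spiro-oxirane F2 with the oxirane oxygen trans to C9. [4-(Benzyloxy)-3-methoxyphenyl]magnesium bromide F3, prepared from purchased 1-(benzyloxy)-4-bromo-2-methoxybenzene and Mg in THF, would open F2 at its CH2 carbon under CuBr·SMe2 catalysis (THF, −30 °C; aq. NH4Cl) to give the silyl-protected tertiary alcohol F4. TBAF in THF would give the diol F5, and acetylation of its primary hydroxyl (Ac2O, pyridine, CH2Cl2, 0 °C) would return to 16.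

Step 10. Electron transfer to the crowded tertiary N–O bond may be slow, and forcing it with heat and acid would expose the benzylic oxolane carbon C2 to epimerisation or ring opening. The fallback introduces the C4 oxygen as a peroxide, which needs only a phosphine for reduction, setting out from 8 and 12 and coming back at 16. Reduction of 12 (SnCl2·2H2O, aq. HCl, 0 °C) would give [4-(benzyloxy)-3-methoxyphenyl]hydrazine F6. Oxidation of F6 with MnO2 under air in MeCN in the presence of 8 would generate the same aryl radical, whose C4 adduct radical is captured by O2 to give the tertiary hydroperoxide F7 (hydroperoxyarylation of an alkene). PPh3 in CH2Cl2 would then reduce F7 to 16. Lower facial selectivity is to be expected with the small oxygen trap, so the C4 epimers would have to be separated.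

Step 3. The alkoxide of 4 may undergo Payne rearrangement (migration of the oxirane toward the benzylic carbon) or open another oxirane before it is alkylated. The fallback makes the ether before the oxirane, setting out from 3 and coming back at 7. Sharpless kinetic resolution of 3 with the antipodal ligand (Ti(OiPr)4, diisopropyl L-(+)-tartrate, TBHP 0.6 equiv, 4 Å MS, CH2Cl2, −20 °C) would consume the (R)-alcohol as its epoxy alcohol and leave (S)-1-[4-(benzyloxy)-3-methoxyphenyl]prop-2-en-1-ol F8. Propargylation (NaH, 5, THF, 0 °C) would give the allyl propargyl ether F9, which has no oxirane to rearrange. Epoxidation of the vinyl group (mCPBA, NaHCO3, CH2Cl2, rt; the terminal alkyne should react far more slowly) would give the oxirane F10 as a mixture of epimers at the oxirane carbon, which is harmless because that carbon becomes the radical centre. Cyclisation with Cp2TiCl as in step 4 would return to 7.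

Further compounds
F1 | step 9 | tert-butyl{[(2S,3R)-2-[4-(benzyloxy)-3-methoxyphenyl]-4-methylideneoxolan-3-yl]methoxy}dimethylsilane | C=C1CO[C@H](c2ccc(OCc3ccccc3)c(OC)c2)[C@H]1CO[Si](C)(C)C(C)(C)C
F2 | step 9 | C4 spiro-oxirane of F1, 6-[4-(benzyloxy)-3-methoxyphenyl]-7-{[tert-butyl(dimethyl)silyl]oxymethyl}-1,5-dioxaspiro[2.4]heptane with the oxirane oxygen trans to the silyloxymethyl arm | C1O[C@@]12CO[C@H](c3ccc(OCc4ccccc4)c(OC)c3)[C@H]2CO[Si](C)(C)C(C)(C)C
F3 | step 9 | [4-(benzyloxy)-3-methoxyphenyl]magnesium bromide | COc1cc([Mg]Br)ccc1OCc1ccccc1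
F4 | step 9 | (3S,4R,5S)-5-[4-(benzyloxy)-3-methoxyphenyl]-3-{[4-(benzyloxy)-3-methoxyphenyl]methyl}-4-{[tert-butyl(dimethyl)silyl]oxymethyl}oxolan-3-ol | COc1cc(C[C@@]2(O)CO[C@H](c3ccc(OCc4ccccc4)c(OC)c3)[C@H]2CO[Si](C)(C)C(C)(C)C)ccc1OCc1ccccc1
F5 | step 9 | (3S,4R,5S)-5-[4-(benzyloxy)-3-methoxyphenyl]-3-{[4-(benzyloxy)-3-methoxyphenyl]methyl}-4-(hydroxymethyl)oxolan-3-ol | COc1cc(C[C@@]2(O)CO[C@H](c3ccc(OCc4ccccc4)c(OC)c3)[C@H]2CO)ccc1OCc1ccccc1
F6 | step 10 | [4-(benzyloxy)-3-methoxyphenyl]hydrazine | COc1cc(NN)ccc1OCc1ccccc1
F7 | step 10 | [(2S,3R,4S)-2-[4-(benzyloxy)-3-methoxyphenyl]-4-{[4-(benzyloxy)-3-methoxyphenyl]methyl}-4-hydroperoxyoxolan-3-yl]methyl acetate | COc1cc(C[C@@]2(OO)CO[C@H](c3ccc(OCc4ccccc4)c(OC)c3)[C@H]2COC(C)=O)ccc1OCc1ccccc1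
F8 | step 3 | (S)-1-[4-(benzyloxy)-3-methoxyphenyl]prop-2-en-1-ol | C=C[C@H](O)c1ccc(OCc2ccccc2)c(OC)c1
F9 | step 3 | 1-(benzyloxy)-2-methoxy-4-[(1S)-1-(prop-2-yn-1-yloxy)prop-2-en-1-yl]benzene | C=C[C@H](OCC#C)c1ccc(OCc2ccccc2)c(OC)c1
F10 | step 3 | 2-[(R)-[4-(benzyloxy)-3-methoxyphenyl](prop-2-yn-1-yloxy)methyl]oxirane, mixture of epimers at the oxirane carbon | COc1cc([C@@H](OCC#C)C2CO2)ccc1OCc1ccccc1
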